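Remark (assumption): the target is a bibenzyl (1,2-diarylethane), so its trivial name is read as 3,3'-dihydroxy-2,6-bis(p-hydroxybenzyl)-5-methoxybibenzyl; the SMILES string defines the structure, and no other structural correction was found necessary.

## Structural features

The target 13 is a bibenzyl: a pentasubstituted benzene (ring A) is joined from C1 through a CH2CH2 bridge to a 3-hydroxyphenyl ring (ring B). Ring A carries a 4-hydroxybenzyl group at C2 (ring C), a free hydroxyl at C3, hydrogen at C4, a methoxy group at C5 and a second 4-hydroxybenzyl group at C6 (ring D), so C6, C1 and C2 bear three contiguous carbon arms. There are four benzene rings, no other ring and no stereocentre, hence no neighbouring stereocentres to relate; every question is one of position and of telling the two ring A oxygens apart. Apart from that one difference (OH at C3, OCH3 at C5), ring A is symmetric about the C1–C4 axis and the two benzyl arms are identical. The fragile parts are the four electron-rich phenols, which oxidise in air as phenoxides, and the two diarylmethane CH2 groups on the resorcinol-type ring A, which ionise easily under acid; benzylic halides or alcohols at these positions would be too labile to carry. The real difficulty is to set three carbon substituents side by side on ring A without Friedel–Crafts benzylation, which could not be kept from C4 or from over-alkylation, and to free only one of two nearly equivalent oxygens. The key step exploits the fact that C2 and C6 are each ortho to one ring A oxygen and para to the other, the sites where a resorcinol diether is formylated. The two methylene carbons can therefore start as ring A aldehyde carbons and, as N-tosylhydrazones, take up rings C and D from an arylboronic acid at the end of the carbon assembly.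

## Logic of the disconnections

13 from 12. Four O–CH3 bonds are restored: one on each of rings B, C and D and the one at C3 of ring A. The cut is placed there because a thiolate removes exactly one methyl group per methoxy-bearing ring. Rings B, C and D have only one, and ring A becomes a phenoxide after its first cleavage, which shields its second methyl ether. The gain is that every oxygen travels as an inert methyl ether, the two ring A oxygens stay equivalent until the last step, and all aryl building blocks are catalogue methyl ethers. Benzyl ethers on the outer rings would fall to the same thiolate and would only add an olefination and a hydrogenolysis, so they are replaced by methyl ethers in 8 and 12. The demand on the forward step is completion on three rings and a stop after one cleavage on ring A.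

12 from 8 and two molecules of 9. The two bonds between the ring A methylene carbons (on C2 and C6) and the ipso carbons of rings C and D are cut. The reason is that these methylene carbons sit where ring A accepts formyl groups, and a hydrazone-derived carbene carbon accepts an aryl group from boron without any benzylic leaving group on the electron-rich ring. The gain is that two identical rings fall away at once and leave a ring A carrying two equal C1 units. The demand is that both arms of 8 insert into a C–B bond rather than dimerise, form azines or attack the neighbouring bridge.

8 from 6 and two molecules of 7. The two C=N bonds are cut. The reason is that 8 is the stable, storable form of the two diazo groups and is made by condensation alone. The gain is small in atoms but removes all hazardous functionality from the isolated intermediates. The demand is only complete twofold condensation at two hindered formyl groups.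

6 from 3 and 5, and 5 from 4. The bond between C1 of ring A and the bridge CH2 is cut, and then the C–B bond of 5. The reason is that C1 lies between the two formyl groups, where a bromine can sit from the very start, and an sp2–sp3 coupling delivers the bridge already saturated. The gain is that ring B with its bridge becomes a catalogue alkene. The demand is a coupling at a bromide flanked by two free formyl groups, with no hydride left to reduce them.

3 from 2, and 2 from 1. The two ring–CHO bonds are cut one after the other. The reason is that both positions beside the bromine are para to one methoxy group and ortho to the other, so electrophilic formylation is directed there, while the bromine marks C1. The gain is a symmetric catalogue bromoarene. The demand is that the second, slower formylation again choose the position beside bromine and not the one between the two methoxy groups.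

## Other disconnections considered

Alternative 1: The cut runs through ring A itself, at C1–C2 and C1–C6. C1 with its arylethyl arm would come from the aldehyde A3, and C2 to C6 with both benzyl arms from the 1,3-diketone A2.
- Forward key step: the dianion of A2 adds through one outer α-carbon to A3, the aldol is acetylated and eliminated in the same flask, and the other outer α-carbon closes the six-membered ring by conjugate addition to give the all-trans dione A1. Dehydrogenation to the resorcinol, methylation of one hydroxyl and hydrogenolysis would follow.
- In favour: all three carbon arms are placed by connectivity alone, with no reliance on site selectivity of aromatic substitution. On this point it is better than the chosen plan, whose second formylation must choose between two open ring positions.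
- Against: a 1,3-diketone dianion is nucleophilic at only one outer carbon, so the closure needs a further deprotonation in the presence of an enone and acetate. A3 is enolisable under a strong base. Three stereocentres are set only to be erased. The aromatising oxidation must spare four electron-rich benzylic positions.
- Comparison: the aromatised ring has two equivalent hydroxyls, so the one-of-two oxygen problem is equal to that of the chosen plan, with no gain. Mechanistically it is a cascade of four ionic events in one flask, against two repeats of one well-understood event. Step economy is worse, at roughly eight steps against six.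

Alternative 2: The cuts are the C2–benzyl, C6–benzyl and C1–Cα bonds around an iodinated C1.
- Forward key step: the aryl iodide A5, two equivalents of the benzylic chloride A6 and the styrene A7 are combined under Pd(OAc)2, tri(2-furyl)phosphine, norbornene and Cs2CO3. Two ortho C–H benzylations are followed by Heck termination to the (E)-stilbene A4. One hydrogenation would then saturate the alkene and remove all four benzyl groups.
- In favour: the two ring A oxygens are differentiated from the start (benzyl against methyl), no thiolate step is needed, and the whole carbon skeleton is assembled in one operation. In step economy (about five steps, longest line about four) and in oxygen differentiation it is better than the chosen plan.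
- Against: both C–H bonds to be activated are wedged between the iodine-bearing carbon and an alkoxy group, the substitution pattern least favourable for palladacycle formation. Benzylic chlorides compete through direct coupling and homocoupling. The sequence must run twice before termination, so mono-benzylated and norbornene-retaining products are the expected leaks.
- Comparison: structurally both plans fix positions before the outer rings arrive; they are equal there. Mechanistically the chosen step is two independent, metal-free events, whereas this one is an ordered four-component palladium sequence with little tolerance for steric load. The chosen plan is longer but each step stands on firmer ground.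

Alternative 3: The cut is through ring A at C2–C3 and C1–C6.
- Forward key step: the Brassard-type diene A9 and the ynone A10 undergo (4+2) cycloaddition, and loss of methanol and of the silyl group aromatises the adduct to the benzophenone A8. Reduction of the ketone to CH2 and debenzylation would follow.
- In favour: the free hydroxyl at C3 and the methoxy group at C5 are set apart by construction, and the regiochemistry follows the polarity of both partners. On oxygen differentiation it is better than the chosen plan.
- Against: a diene substituted at its nucleophilic terminus and a β-alkyl ynone are both sluggish partners, and the ring is formed with five contiguous substituents in one event. A9 is hydrolytically labile and needs about three steps, A10 two or three. One benzyl carbon arrives at the wrong oxidation level and must be reduced.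
- Comparison: both plans bring in outer rings with their oxygen pattern fixed by the reagent; they are equal there. Mechanistically the chosen step acts on a preformed ring, whereas this one builds ring A with a regiochemical and steric demand. Step economy is worse, at roughly nine steps against six.

Key step: step 5

## Route

Step 1
Reactants: 1 1-bromo-3,5-dimethoxybenzene
Product: 2 2-bromo-4,6-dimethoxybenzaldehyde
Conditions: POCl3, DMF, 0 to 90 °C; then ice/H2O
Reagents that add atoms: N,N-dimethylformamide, CN(C)C=O (formyl carbon); water, O (formyl oxygen)
Why: Vilsmeier–Haack formylation; the chloroiminium electrophile attacks beside the bromine, para to one methoxy group and ortho to the other, in preference to the more crowded site between the two methoxy groups, and the deactivated product does not react a second time, so the reaction should stop at the monoaldehyde.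

Step 2
Reactants: 2 2-bromo-4,6-dimethoxybenzaldehyde
Product: 3 2-bromo-4,6-dimethoxybenzene-1,3-dicarbaldehyde
Conditions: Cl2CHOMe, TiCl4, CH2Cl2, 0 °C to rt; then ice/aq. HCl
Reagents that add atoms: dichloromethyl methyl ether, COC(Cl)Cl (formyl carbon); water, O (formyl oxygen)
Why: Rieche formylation; the TiCl4-activated reagent is a stronger electrophile than the Vilsmeier reagent and should substitute the ring once more at the remaining position beside bromine, which is para to the C6 methoxy group and meta to the formyl group, whereas the other open site is squeezed between two methoxy groups, one of them held in place by the neighbouring carbonyl group.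

Step 3
Reactants: 4 3-methoxystyrene; 3 2-bromo-4,6-dimethoxybenzene-1,3-dicarbaldehyde
Product: 6 2-[2-(3-methoxyphenyl)ethyl]-4,6-dimethoxybenzene-1,3-dicarbaldehyde, via 9-[2-(3-methoxyphenyl)ethyl]-9-borabicyclo[3.3.1]nonane 5 (not isolated)
Conditions: 4 (slight excess), 9-BBN-H, THF, 0 °C to rt; then aq. K3PO4, 3, Pd(OAc)2 (5 mol %), SPhos, THF/H2O, 60 °C
Reagents that add atoms: none
Why: Anti-Markovnikov hydroboration followed by B-alkyl Suzuki–Miyaura coupling; the C–Br bond lies between two electron-withdrawing formyl groups and should add readily to zerovalent palladium (formed in the flask from divalent Pd(OAc)2), the bulky biarylphosphine favours reductive elimination at the di-ortho-substituted centre over β-hydride elimination, and the alkene excess plus addition of base before 3 leaves no B–H to reduce the aldehydes.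

Step 4
Reactants: 6 2-[2-(3-methoxyphenyl)ethyl]-4,6-dimethoxybenzene-1,3-dicarbaldehyde; 7 p-toluenesulfonyl hydrazide
Product: 8 bis(N-tosylhydrazone) of 6, both C=N bonds E
Conditions: 7 (2.2 equiv), MeOH, 60 °C; cool, filter
Reagents that add atoms: none
Why: Twofold condensation of aldehyde and sulfonyl hydrazide; the sparingly soluble bis(hydrazone) should crystallise from methanol, which drives the reaction to completion and gives a stable solid in place of a diazo compound.

Step 5
Reactants: 8 bis(N-tosylhydrazone) of 6; 9 4-methoxyphenylboronic acid
Product: 12 2,4-bis(4-methoxybenzyl)-3-[2-(3-methoxyphenyl)ethyl]-1,5-dimethoxybenzene, via 1,3-bis(diazomethyl)-4,6-dimethoxy-2-[2-(3-methoxyphenyl)ethyl]benzene 10 (not isolated), via twofold benzylic boronic acid 11 (not isolated)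
Conditions: 9 (4 equiv), K2CO3 (5 equiv), 1,4-dioxane, 110 °C, argon; 8 added in portions
Reagents that add atoms: none
Why: K2CO3 deprotonates each sulfonylhydrazone N–H and the salt loses p-toluenesulfinate on heating (Bamford–Stevens fragmentation), so each arm becomes an aryldiazomethane, drawn for both arms in 10. The nucleophilic diazo carbon adds to the empty orbital on boron of 9, and the boronate undergoes 1,2-migration of the 4-methoxyphenyl group from boron to carbon with loss of dinitrogen, giving the benzylic boronic acid arm of 11. Under the hot basic conditions this crowded, doubly benzylic C–B bond is protodeboronated, which leaves the CH2 group and erases the two transient boron-bearing stereocentres of 11, so 12 has none. The closest known reaction type is the metal-free reductive coupling of aldehyde N-tosylhydrazones with arylboronic acids (Barluenga coupling), run here twice on one ring; the arms are meta to each other and react independently, and 10 and 11 show both arms at the same stage only for clarity. No ring is closed and no regiochemical choice exists, because the carbene carbons are the former formyl carbons and the new aryl carbon is the one that carried boron. The selectivity needed is chemoselectivity for insertion into the C–B bond over azine formation, carbene dimerisation, recombination with sulfinate to a sulfone and carbene C–H insertion into the neighbouring ethylene bridge. It is secured by the sparingly soluble base, which releases the diazo groups slowly, by portionwise addition of 8 to an excess of 9, by the high migratory aptitude of the electron-rich aryl group, and by the two ortho substituents of each arm, which hinder bimolecular azine formation.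

Step 6
Reactants: 12 2,4-bis(4-methoxybenzyl)-3-[2-(3-methoxyphenyl)ethyl]-1,5-dimethoxybenzene
Product: 13 3,3'-dihydroxy-2,6-bis(p-hydroxybenzyl)-5-methoxybibenzyl
Conditions: NaSEt (12 equiv), DMF, 140–150 °C, argon; then dil. HCl, 0 °C
Reagents that add atoms: none
Why: SN2 dealkylation of aryl methyl ethers by thiolate; rings B, C and D each lose their only methyl group, while on ring A the phenoxide formed by the first cleavage makes the ring a far poorer leaving group for the second, so the two equivalent methoxy groups are desymmetrised, one survives, and mildly acidic work-up should give 13.

## Compound list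

1 | 1-bromo-3,5-dimethoxybenzene | COc1cc(Br)cc(OC)c1 | starting material
2 | 2-bromo-4,6-dimethoxybenzaldehyde | COc1cc(Br)c(C=O)c(OC)c1 | intermediate
3 | 2-bromo-4,6-dimethoxybenzene-1,3-dicarbaldehyde | COc1cc(OC)c(C=O)c(Br)c1C=O | intermediate
4 | 3-methoxystyrene (1-ethenyl-3-methoxybenzene) | C=Cc1cccc(OC)c1 | starting material
5 | 9-[2-(3-methoxyphenyl)ethyl]-9-borabicyclo[3.3.1]nonane (formed in the flask, not isolated) | COc1cccc(CCB2C3CCCC2CCC3)c1 | intermediate
6 | 2-[2-(3-methoxyphenyl)ethyl]-4,6-dimethoxybenzene-1,3-dicarbaldehyde | COc1cc(OC)c(C=O)c(CCc2cccc(OC)c2)c1C=O | intermediate
7 | p-toluenesulfonyl hydrazide | Cc1ccc(S(=O)(=O)NN)cc1 | starting material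
8 | bis(N-tosylhydrazone) of 6, both C=N bonds E | COc1cc(OC)c(/C=N/NS(=O)(=O)c2ccc(C)cc2)c(CCc2cccc(OC)c2)c1/C=N/NS(=O)(=O)c1ccc(C)cc1 | intermediate
9 | 4-methoxyphenylboronic acid | COc1ccc(B(O)O)cc1 | starting material
10 | 1,3-bis(diazomethyl)-4,6-dimethoxy-2-[2-(3-methoxyphenyl)ethyl]benzene (formed in the flask, not isolated) | COc1cc(OC)c(C=[N+]=[N-])c(CCc2cccc(OC)c2)c1C=[N+]=[N-] | intermediate
11 | {4,6-dimethoxy-2-[2-(3-methoxyphenyl)ethyl]-1,3-phenylene}bis[(4-methoxyphenyl)methylene]diboronic acid, the twofold benzylic boronic acid (two transient stereocentres, mixture of diastereomers, not isolated) | COc1cc(OC)c(C(B(O)O)c2ccc(OC)cc2)c(CCc2cccc(OC)c2)c1C(B(O)O)c1ccc(OC)cc1 | intermediate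
12 | 2,4-bis(4-methoxybenzyl)-3-[2-(3-methoxyphenyl)ethyl]-1,5-dimethoxybenzene | COc1cc(OC)c(Cc2ccc(OC)cc2)c(CCc2cccc(OC)c2)c1Cc1ccc(OC)cc1 | intermediate
13 | 3,3'-dihydroxy-2,6-bis(p-hydroxybenzyl)-5-methoxybibenzyl (achiral) | COc1cc(O)c(Cc2ccc(O)cc2)c(CCc2cccc(O)c2)c1Cc1ccc(O)cc1 | target

## Step count and least certain steps

Total step count: 6. Longest linear sequence: 6 steps (1 to 2 to 3 to 6 to 8 to 12 to 13); 4, 7 and 9 are catalogue chemicals and 5 is made and used in the flask of step 3.

Step 5 (key step). The likeliest failure is diversion of a diazo arm before it meets the boronic acid: azine formation, recombination with sulfinate, or carbene insertion into a C–H bond of the neighbouring bridge. Incomplete protodeboronation of one arm is also possible. Because two arms must both succeed, any leak is felt twice. Fallback from 6, returning at 12: twofold addition of 4-methoxyphenylmagnesium bromide (THF, 0 °C) should give {4,6-dimethoxy-2-[2-(3-methoxyphenyl)ethyl]-1,3-phenylene}bis[(4-methoxyphenyl)methanol] F1. Ionic hydrogenation (Et3SiH, CF3CO2H, CH2Cl2, 0 °C) should then ionise each doubly benzylic carbinol, stabilised by the ortho and para methoxy groups, and reduce it to the methylene of 12.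

Step 2. The second electrophilic substitution may stall on a ring deactivated by one formyl group and crowded by bromine, or lose positional control towards the site between the methoxy groups. Lewis-acid cleavage of the methoxy group next to the carbonyl is a further leak. Fallback from 1 (with 5), returning at 6: B-alkyl Suzuki–Miyaura coupling of 1 with 5 should give 1-[2-(3-methoxyphenyl)ethyl]-3,5-dimethoxybenzene F2. Twofold bromination with N-bromosuccinimide (MeCN, 0 °C) is directed to the two ring A positions beside the chain, each para to a methoxy group, and should give 2,4-dibromo-1,5-dimethoxy-3-[2-(3-methoxyphenyl)ethyl]benzene F3. Twofold bromine–lithium exchange (t-BuLi, THF, −78 °C) and quenching with DMF should then give 6. In this fallback halogenation, not formylation, decides the positions, and the aldehydes are made without a Lewis acid.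

Step 3. Hydride transfer from boron to a formyl group, or slow transmetalation at the bromide between two formyl groups followed by loss of bromine or β-hydride elimination, would erode the coupling. Fallback from 3, returning at 6: Negishi coupling with [2-(3-methoxyphenyl)ethyl]zinc bromide F4, made from commercial 1-(2-bromoethyl)-3-methoxybenzene with zinc dust and LiCl in THF, under Pd(OAc)2/SPhos in THF at rt to 50 °C. Alkylzinc halides do not add to aldehydes under these conditions and carry no hydride.

Step 6. The dealkylation may stall before all four methyl groups are gone as the polyphenoxide salts out, or slowly remove the second ring A methyl group under prolonged forcing. Fallback from 3, returning at 13, with orthogonal benzyl protection and no thiolate: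
- Chelation-controlled cleavage of one methoxy group next to a formyl group (BCl3, CH2Cl2, −78 to 0 °C) should give 2-bromo-4-hydroxy-6-methoxybenzene-1,3-dicarbaldehyde F5.
- Benzylation (BnBr, K2CO3, DMF) should give 4-benzyloxy-2-bromo-6-methoxybenzene-1,3-dicarbaldehyde F6.
- Wittig methylenation of commercial 3-benzyloxybenzaldehyde should give 3-benzyloxystyrene F7 (the same compound as A7), and 9-BBN-H should convert it into 9-[2-(3-benzyloxyphenyl)ethyl]-9-borabicyclo[3.3.1]nonane F8.
- Coupling of F8 with F6 as in step 3 should give 4-benzyloxy-2-[2-(3-benzyloxyphenyl)ethyl]-6-methoxybenzene-1,3-dicarbaldehyde F9.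
- Condensation with 7 should give its bis(N-tosylhydrazone) F10.
- Coupling with commercial 4-benzyloxyphenylboronic acid as in step 5 should give 1-benzyloxy-2,4-bis(4-benzyloxybenzyl)-3-[2-(3-benzyloxyphenyl)ethyl]-5-methoxybenzene F11.
- Hydrogenolysis (H2, Pd/C, EtOAc/MeOH) should remove all four benzyl groups and give 13.

## Further compounds

F1 | step 5 | {4,6-dimethoxy-2-[2-(3-methoxyphenyl)ethyl]-1,3-phenylene}bis[(4-methoxyphenyl)methanol] (mixture of diastereomers) | COc1cc(OC)c(C(O)c2ccc(OC)cc2)c(CCc2cccc(OC)c2)c1C(O)c1ccc(OC)cc1
F2 | step 2 | 1-[2-(3-methoxyphenyl)ethyl]-3,5-dimethoxybenzene | COc1cccc(CCc2cc(OC)cc(OC)c2)c1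
F3 | step 2 | 2,4-dibromo-1,5-dimethoxy-3-[2-(3-methoxyphenyl)ethyl]benzene | COc1cc(OC)c(Br)c(CCc2cccc(OC)c2)c1Br
F4 | step 3 | [2-(3-methoxyphenyl)ethyl]zinc bromide | COc1cccc(CC[Zn]Br)c1
F5 | step 6 | 2-bromo-4-hydroxy-6-methoxybenzene-1,3-dicarbaldehyde | COc1cc(O)c(C=O)c(Br)c1C=O
F6 | step 6 | 4-benzyloxy-2-bromo-6-methoxybenzene-1,3-dicarbaldehyde | COc1cc(OCc2ccccc2)c(C=O)c(Br)c1C=O
F7 | step 6 | 3-benzyloxystyrene | C=Cc1cccc(OCc2ccccc2)c1
F8 | step 6 | 9-[2-(3-benzyloxyphenyl)ethyl]-9-borabicyclo[3.3.1]nonane | C(Oc1cccc(CCB2C3CCCC2CCC3)c1)c1ccccc1
F9 | step 6 | 4-benzyloxy-2-[2-(3-benzyloxyphenyl)ethyl]-6-methoxybenzene-1,3-dicarbaldehyde | COc1cc(OCc2ccccc2)c(C=O)c(CCc2cccc(OCc3ccccc3)c2)c1C=O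
F10 | step 6 | bis(N-tosylhydrazone) of F9, both C=N bonds E | COc1cc(OCc2ccccc2)c(/C=N/NS(=O)(=O)c2ccc(C)cc2)c(CCc2cccc(OCc3ccccc3)c2)c1/C=N/NS(=O)(=O)c1ccc(C)cc1
F11 | step 6 | 1-benzyloxy-2,4-bis(4-benzyloxybenzyl)-3-[2-(3-benzyloxyphenyl)ethyl]-5-methoxybenzene | COc1cc(OCc2ccccc2)c(Cc2ccc(OCc3ccccc3)cc2)c(CCc2cccc(OCc3ccccc3)c2)c1Cc1ccc(OCc2ccccc2)cc1
A1 | alternative 1 | all-trans 4,6-bis(4-benzyloxybenzyl)-5-[2-(3-benzyloxyphenyl)ethyl]cyclohexane-1,3-dione (meso; benzyl groups cis to each other, both trans to the arylethyl group) | O=C1CC(=O)[C@@H](Cc2ccc(OCc3ccccc3)cc2)[C@H](CCc2cccc(OCc3ccccc3)c2)[C@H]1Cc1ccc(OCc2ccccc2)cc1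
A2 | alternative 1 | 1,7-bis(4-benzyloxyphenyl)heptane-3,5-dione | O=C(CCc1ccc(OCc2ccccc2)cc1)CC(=O)CCc1ccc(OCc2ccccc2)cc1
A3 | alternative 1 | 3-(3-benzyloxyphenyl)propanal | O=CCCc1cccc(OCc2ccccc2)c1
A4 | alternative 2 | 1-benzyloxy-2,4-bis(4-benzyloxybenzyl)-3-[(E)-2-(3-benzyloxyphenyl)ethenyl]-5-methoxybenzene | COc1cc(OCc2ccccc2)c(Cc2ccc(OCc3ccccc3)cc2)c(/C=C/c2cccc(OCc3ccccc3)c2)c1Cc1ccc(OCc2ccccc2)cc1
A5 | alternative 2 | 1-benzyloxy-3-iodo-5-methoxybenzene | COc1cc(I)cc(OCc2ccccc2)c1
A6 | alternative 2 | 4-benzyloxybenzyl chloride | ClCc1ccc(OCc2ccccc2)cc1
A7 | alternative 2 | 3-benzyloxystyrene | C=Cc1cccc(OCc2ccccc2)c1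
A8 | alternative 3 | (4-benzyloxyphenyl){3-(4-benzyloxybenzyl)-2-[2-(3-benzyloxyphenyl)ethyl]-6-hydroxy-4-methoxyphenyl}methanone | COc1cc(O)c(C(=O)c2ccc(OCc3ccccc3)cc2)c(CCc2cccc(OCc3ccccc3)c2)c1Cc1ccc(OCc2ccccc2)cc1
A9 | alternative 3 | {[5-(4-benzyloxyphenyl)-1,3-dimethoxypenta-1,3-dien-1-yl]oxy}trimethylsilane (double-bond geometry not defined) | COC(O[Si](C)(C)C)=CC(OC)=CCc1ccc(OCc2ccccc2)cc1
A10 | alternative 3 | 1-(4-benzyloxyphenyl)-5-(3-benzyloxyphenyl)pent-2-yn-1-one | O=C(C#CCCc1cccc(OCc2ccccc2)c1)c1ccc(OCc2ccccc2)cc1
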